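## Retrosynthetic overview
1. The target comes from its methyl ester 18. The carboxyl sits on a quaternary carbon next to a second quaternary carbon, so the ester is cleaved last by SN2 attack at the O‑methyl group.
2. 18 comes from one intramolecular Diels–Alder (IMDA) of the linear (2E,4Z,7E,9E,11E,13E)‑hexaenoate 17. Cyclopentene and cyclohexene close together (bonds C3–C7 and C2–C10), and the single C6 methyl stereocentre sets C3a, C4, C5 and C7a.
3. The C3–C4 bond of 17 is made at a cathode by Ni‑catalysed electroreductive cross‑coupling of (Z)‑alkenyl iodide 15 with (E)‑bromoacrylate 16.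
4. 15 comes from an iodo‑Wittig reaction on α‑methyl aldehyde 12. The phenyl‑tetraene arm comes from three formyl‑ylide Wittig homologations and one benzylphosphonate HWE.
5. The C6 stereocentre is bought as (R)‑Roche ester.

Assumption: 5, 9, 13 and 16 are purchased; if 16 is unavailable, it is made from methyl methacrylate by Br2 addition and DBU elimination (2 steps, off the linear sequence).

Locants: linear compounds use the numbering of hexaenoate 17 (C1 = ester C=O, C14 = CHPh). Bicycles use 1H‑indene numbering. All polyenes are handled under Ar, in the dark, with a trace of BHT.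

## Route

**Step 1**
Reactants: 1 methyl (R)‑3‑hydroxy‑2‑methylpropanoate; 2 tert‑butyldimethylsilyl chloride
Product: 3 methyl (R)‑3‑[(tert‑butyldimethylsilyl)oxy]‑2‑methylpropanoate
Conditions: TBSCl, imidazole, CH2Cl2, 0 °C to rt
Reagents that add atoms: TBSCl, CC(C)(C)[Si](C)(C)Cl
Why: Standard silyl ether protection differentiates the two termini of the chiral‑pool unit without touching the stereocentre.

**Step 2**
Reactants: 3
Product: 4 (R)‑3‑[(tert‑butyldimethylsilyl)oxy]‑2‑methylpropanal
Conditions: DIBAL‑H (1.1 equiv), CH2Cl2, −78 °C; Rochelle salt work‑up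
Reagents that add atoms: none
Why: In this DIBAL‑H partial reduction the tetrahedral aluminate survives at −78 °C, so the ester stops at the aldehyde without epimerisation.

**Step 3**
Reactants: 4; 5 2‑(triphenylphosphoranylidene)propanal
Product: 6 (2E,4S)‑5‑[(tert‑butyldimethylsilyl)oxy]‑2,4‑dimethylpent‑2‑enal
Conditions: 5 (1.3 equiv), toluene, 90 °C
Reagents that add atoms: 5, CC(C=O)=P(c1ccccc1)(c1ccccc1)c1ccccc1
Why: Wittig olefination with a neutral stabilised ylide is E‑selective, stops at the much less electrophilic enal, and leaves the stereocentre intact (the descriptor changes for CIP reasons only).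

**Step 4**
Reactants: 6; 5
Product: 7 (2E,4E,6S)‑7‑[(tert‑butyldimethylsilyl)oxy]‑2,4,6‑trimethylhepta‑2,4‑dienal
Conditions: 5 (1.5 equiv), toluene, 110 °C
Reagents that add atoms: 5, CC(C=O)=P(c1ccccc1)(c1ccccc1)c1ccccc1
Why: A second E‑selective stabilised‑ylide Wittig homologation delivers the next aldehyde directly, so no redox adjustment is needed.

**Step 5**
Reactants: 7; 5
Product: 8 (2E,4E,6E,8S)‑9‑[(tert‑butyldimethylsilyl)oxy]‑2,4,6,8‑tetramethylnona‑2,4,6‑trienal
Conditions: 5 (1.5–2 equiv), toluene, 110 °C, stopped at full conversion of 7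
Reagents that add atoms: 5, CC(C=O)=P(c1ccccc1)(c1ccccc1)c1ccccc1
Why: This is a third E‑selective Wittig homologation, and the more conjugated trienal product reacts more slowly than 7, which limits over‑homologation.

**Step 6**
Reactants: 8; 9 diethyl benzylphosphonate
Product: 10 tert‑butyl(dimethyl){[(2S,3E,5E,7E,9E)‑2,4,6,8‑tetramethyl‑10‑phenyldeca‑3,5,7,9‑tetraen‑1‑yl]oxy}silane
Conditions: 9, n‑BuLi, THF, −78 °C; then 8, −78 to 0 °C
Reagents that add atoms: 9, CCOP(=O)(Cc1ccccc1)OCC
Why: Horner–Wadsworth–Emmons olefination with a benzyl phosphonate anion gives the (E)‑styryl terminus, and carbonyl addition at low temperature outruns deprotonation at the remote vinylogous C–H.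

**Step 7**
Reactants: 10
Product: 11 (2S,3E,5E,7E,9E)‑2,4,6,8‑tetramethyl‑10‑phenyldeca‑3,5,7,9‑tetraen‑1‑ol
Conditions: TBAF, THF, 0 °C to rt
Reagents that add atoms: none
Why: Fluoride desilylation avoids the acid that a tetraene would not tolerate.

**Step 8**
Reactants: 11
Product: 12 (2S,3E,5E,7E,9E)‑2,4,6,8‑tetramethyl‑10‑phenyldeca‑3,5,7,9‑tetraenal (used crude at once)
Conditions: Dess–Martin periodinane, NaHCO3, CH2Cl2, 0 °C, 30 min; cold filtration through a short plug
Reagents that add atoms: none
Why: Buffered Dess–Martin oxidation uses no amine base, so the α‑methyl β,γ‑unsaturated aldehyde is neither epimerised nor drawn into conjugation.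

**Step 9**
Reactants: 12; 13 ethyltriphenylphosphonium iodide; 14 iodine
Product: 15 [(1E,3E,5E,7E,9S,10Z)‑11‑iodo‑3,5,7,9‑tetramethyldodeca‑1,3,5,7,10‑pentaen‑1‑yl]benzene
Conditions: 13, n‑BuLi, THF, rt; I2 (0.98 equiv vs ylide), −78 °C; NaHMDS, −20 °C; then 12, −78 °C, 1 h
Reagents that add atoms: 13, CC[P+](c1ccccc1)(c1ccccc1)c1ccccc1.[I-]; iodine, II
Why: In this Stork–Zhao‑type iodo‑Wittig the reactive α‑iodo ylide adds under kinetic control at −78 °C to give the (Z)‑2‑iodoalkene (I cis to the chain) faster than 12 can enolise, so the stereocentre is kept.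

**Step 10**
Reactants: 15; 16 methyl (E)‑3‑bromo‑2‑methylprop‑2‑enoate
Product: 17 methyl (2E,4Z,6S,7E,9E,11E,13E)‑2,4,6,8,10,12‑hexamethyl‑14‑phenyltetradeca‑2,4,7,9,11,13‑hexaenoate
Conditions: undivided cell, Zn(+)/Ni foam(−), NiBr2·dme (10 mol %), dtbbpy (12 mol %), NaI (0.2 M), DMA, 16 (3 equiv, syringe pump), 4 mA constant current until 15 is consumed (about 4 F/mol), 10 °C, Ar, dark; cold aq. NH4Cl/EDTA work‑up, short silica plug below 10 °C (any 18 already formed is carried along)
Reagents that add atoms: 16, COC(=O)/C(C)=C/Br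
Why: Proposed new method: cathodically regenerated (dtbbpy)Ni(0) should insert first into the electron‑poor, unhindered C–Br bond of 16, the alkenyl–Ni(II) is reduced near −1.2 V vs SCE (positive of the polyene, ester and C–I waves) to alkenyl–Ni(I), which takes up the weaker C–I bond of 15 by concerted geometry‑retaining oxidative addition and reductively eliminates the C3–C4 bond to give (2E,4Z)‑17 with no base and no preformed organometallic (so the doubly allylic C6–H stereocentre is untouched), while syringe‑pump addition keeps 16 scarce so that alkenyl–Ni(I) meets 15 rather than a second 16; the closest known reaction types are Ni/bipyridine electroreductive couplings of alkenyl halides (homocoupling and aryl–alkenyl) and metal‑powder‑driven alkenyl–alkenyl cross‑electrophile coupling.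

**Step 11**
Reactants: 17
Product: 18 methyl (1R,3aR,4R,5S,7aS)‑1,3,4,5,7‑pentamethyl‑5‑[(1E,3E)‑2‑methyl‑4‑phenylbuta‑1,3‑dien‑1‑yl]‑3a,4,5,7a‑tetrahydro‑1H‑indene‑4‑carboxylate
Conditions: toluene (0.01 M), BHT (5 mol %), 70 °C, 16 h, Ar, dark
Reagents that add atoms: none
Why: In this thermal intramolecular Diels–Alder reaction the Z‑C4=C5 alkene holds dienophile C2=C3 over diene C7–C10, suprafacial addition maps 2E onto cis CO2Me/H‑3a and 7E,9E onto cis H‑7a/5‑Me, the ester‑endo (tether‑exo) transition state gives the trans ring fusion, and with C6–H eclipsing C7=C8 (A1,3 strain with the C8 methyl) the dienophile reaches the diene face anti to the C6 methyl, so the purchased stereocentre sets C3a, C4, C5 and C7a.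

**Step 12**
Reactants: 18
Product: 19 27‑nor‑zyggomphic acid B, (1R,3aR,4R,5S,7aS)‑1,3,4,5,7‑pentamethyl‑5‑[(1E,3E)‑2‑methyl‑4‑phenylbuta‑1,3‑dien‑1‑yl]‑3a,4,5,7a‑tetrahydro‑1H‑indene‑4‑carboxylic acid
Conditions: LiI (10 equiv), pyridine, reflux, Ar; then aq. citric acid
Reagents that add atoms: none
Why: Nucleophilic O‑demethylation (SN2 of iodide at the methyl carbon) bypasses the inaccessible carbonyl, and no stereocentre or alkene is affected.

## Compound list
1 | methyl (R)‑3‑hydroxy‑2‑methylpropanoate | COC(=O)[C@H](C)CO | starting material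
2 | tert‑butyldimethylsilyl chloride | CC(C)(C)[Si](C)(C)Cl | starting material
3 | methyl (R)‑3‑(TBSO)‑2‑methylpropanoate | COC(=O)[C@H](C)CO[Si](C)(C)C(C)(C)C | intermediate
4 | (R)‑3‑(TBSO)‑2‑methylpropanal | O=C[C@H](C)CO[Si](C)(C)C(C)(C)C | intermediate
5 | 2‑(triphenylphosphoranylidene)propanal | CC(C=O)=P(c1ccccc1)(c1ccccc1)c1ccccc1 | starting material
6 | (2E,4S)‑5‑(TBSO)‑2,4‑dimethylpent‑2‑enal | O=C/C(C)=C/[C@H](C)CO[Si](C)(C)C(C)(C)C | intermediate
7 | (2E,4E,6S)‑7‑(TBSO)‑2,4,6‑trimethylhepta‑2,4‑dienal | O=C/C(C)=C/C(C)=C/[C@H](C)CO[Si](C)(C)C(C)(C)C | intermediate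
8 | (2E,4E,6E,8S)‑9‑(TBSO)‑2,4,6,8‑tetramethylnona‑2,4,6‑trienal | O=C/C(C)=C/C(C)=C/C(C)=C/[C@H](C)CO[Si](C)(C)C(C)(C)C | intermediate
9 | diethyl benzylphosphonate | CCOP(=O)(Cc1ccccc1)OCC | starting material
10 | TBS ether of (2S,3E,5E,7E,9E)‑2,4,6,8‑tetramethyl‑10‑phenyldeca‑3,5,7,9‑tetraen‑1‑ol | c1ccccc1/C=C/C(C)=C/C(C)=C/C(C)=C/[C@H](C)CO[Si](C)(C)C(C)(C)C | intermediate
11 | (2S,3E,5E,7E,9E)‑2,4,6,8‑tetramethyl‑10‑phenyldeca‑3,5,7,9‑tetraen‑1‑ol | c1ccccc1/C=C/C(C)=C/C(C)=C/C(C)=C/[C@H](C)CO | intermediate
12 | (2S,3E,5E,7E,9E)‑2,4,6,8‑tetramethyl‑10‑phenyldeca‑3,5,7,9‑tetraenal | c1ccccc1/C=C/C(C)=C/C(C)=C/C(C)=C/[C@H](C)C=O | intermediate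
13 | ethyltriphenylphosphonium iodide | CC[P+](c1ccccc1)(c1ccccc1)c1ccccc1.[I-] | starting material
14 | iodine | II | starting material
15 | [(1E,3E,5E,7E,9S,10Z)‑11‑iodo‑3,5,7,9‑tetramethyldodeca‑1,3,5,7,10‑pentaen‑1‑yl]benzene | c1ccccc1/C=C/C(C)=C/C(C)=C/C(C)=C/[C@H](C)/C=C(/C)I | intermediate
16 | methyl (E)‑3‑bromo‑2‑methylprop‑2‑enoate | COC(=O)/C(C)=C/Br | starting material
17 | methyl (2E,4Z,6S,7E,9E,11E,13E)‑2,4,6,8,10,12‑hexamethyl‑14‑phenyltetradeca‑2,4,7,9,11,13‑hexaenoate | c1ccccc1/C=C/C(C)=C/C(C)=C/C(C)=C/[C@H](C)/C=C(/C)\C=C(/C)C(=O)OC | intermediate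
18 | methyl ester of the target, (1R,3aR,4R,5S,7aS) | CC1=C[C@](C)(/C=C(C)/C=C/c2ccccc2)[C@](C)(C(=O)OC)[C@H]2C(C)=C[C@@H](C)[C@H]12 | intermediate
19 | 27‑nor‑zyggomphic acid B | CC1=C[C@](C)(/C=C(C)/C=C/c2ccccc2)[C@](C)(C(=O)O)[C@H]2C(C)=C[C@@H](C)[C@H]12 | target

## Step count
Total steps: 12. Longest linear sequence: 12 (fully linear; every partner is purchased). Steps 10 and 11 can be run back to back without chromatography of 17, but they are counted separately.

## Three steps most likely to fail
1. **Step 10 (new electroreductive alkenyl–alkenyl coupling).**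
   - Risks: homocoupling of either halide, Z→E leakage at nickel (which gives an all‑E hexaenoate that cannot cyclise), hydrodehalogenation, and polyene binding to Ni(0).
   - Fallback (known chemistry): drop the halide–halide coupling and build the Z‑dienoate by olefination.
     - From 12, run a Z‑selective Ando HWE with ethyl 2‑(di‑o‑tolyloxyphosphoryl)propanoate, then DIBAL‑H, then MnO2, then Ph3P=C(Me)CO2Me to reach 17.
     - This replaces steps 9–10 and adds 2 steps net. Steps 11–12 are unchanged.
2. **Step 11 (IMDA forming two adjacent quaternary carbons and a trans ring fusion).**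
   - Risks:
     - Slow cyclisation.
     - Competing tether‑endo (cis‑fused) adduct.
     - A [1,5]‑H shift of C6–H along the Z‑dienoate at higher temperature, which would destroy the only controlling stereocentre.
   - Fallback: change the oxidation level of the dienophile.
     - Reduce 17 with DIBAL‑H and oxidise with MnO2 to the (2E,4Z)‑dienal.
     - Cyclise this much more reactive enal at or below rt. Me2AlCl in CH2Cl2 at −78 to −20 °C can be used if needed, and it also reinforces carbonyl‑endo, trans‑fused selectivity.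
     - Convert the aldehyde directly to 19 by Pinnick oxidation with 2‑methyl‑2‑butene as scavenger.
     - This replaces steps 11–12, adds 2 steps, and removes the hindered ester cleavage.
3. **Step 9 (iodo‑Wittig on the labile aldehyde 12 from step 8).**
   - Risks: epimerisation or conjugation of 12, and a modest yield or Z:E ratio.
   - Fallback: reverse the order of arm construction.
     - Start from (S)‑Roche ester and run the iodo‑Wittig on the configurationally robust silyloxy aldehyde (ent‑4).
     - Deprotect, oxidise, and grow the tetraene arm from an aldehyde flanked only by the iodoalkene.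
     - Do the first homologation at rt with Ph3P=C(Me)CO2Et, followed by DIBAL‑H and MnO2. This converges on 15.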